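## Retrosynthetic overview

1. The C6 ester bond is cut last: a silyl-protected epoxy diol core is joined to 4-(benzyloxy)-3-methoxybenzoyl chloride; only the TBS-to-acetate exchange at C2 and debenzylation follow.
2. The aroyl fragment comes from catechol (mono-methylation, para-bromination, benzylation, Br/Li exchange with CO2, acid chloride).
3. In the core, the oxirane is formed last (epoxidation directed by the C6–OH), after the seven-membered ring is closed by ring-closing metathesis (C8=C9) and the C4 carbinol is made by isopropyl addition.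
4. The cyclopentane is the first ring, taken from the chiral pool; C1, C5 and C6 are set in one three-component coupling of Me2CuLi, a 3-allyl-4-silyloxycyclopentenone and 3-methylbut-3-enal.
5. That enone comes from (S)-4-hydroxycyclopent-2-en-1-one by conjugate allylation and Saegusa–Ito oxidation.

Assumption: (S)-4-hydroxycyclopent-2-en-1-one is bought enantiopure. Bicyclic compounds are named with daucane numbering: C1 ring-fusion C–CH3, C2 CH–O, C3 CH2, C4 C(OH)(i-Pr), C5 ring-fusion CH, C6 CH–O, C7 CH2, C8 C–CH3, C9 CH, C10 CH2. H-5, 2-O, 6-O and the epoxide oxygen lie on the face opposite the C1 methyl; 4-OH lies on the methyl face.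

## Route

Step 1
Reactants: 1 (S)-4-hydroxycyclopent-2-en-1-one
Product: 2 (S)-4-[(tert-butyldimethylsilyl)oxy]cyclopent-2-en-1-one
Conditions: TBSCl, imidazole, CH2Cl2, 0 °C → rt
Reagents that add atoms: tert-butyldimethylsilyl chloride, CC(C)(C)[Si](C)(C)Cl
Why: Imidazole-promoted silyl ether formation on the secondary alcohol; the carbinol centre (the future C2) is not touched.

Step 2
Reactants: 2 (S)-4-[(tert-butyldimethylsilyl)oxy]cyclopent-2-en-1-one
Product: 3 tert-butyldimethyl{[(1S,2S)-2-(prop-2-en-1-yl)-4-[(trimethylsilyl)oxy]cyclopent-3-en-1-yl]oxy}silane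
Conditions: CH2=CHCH2MgBr, CuBr·SMe2, LiCl, TMSCl, THF, −78 °C; Et3N, aq NaHCO3
Reagents that add atoms: allylmagnesium bromide, C=CC[Mg]Br; chlorotrimethylsilane, C[Si](C)(C)Cl
Why: TMSCl-accelerated conjugate addition of an allylcopper reagent outruns 1,2-addition and traps the enolate regiospecifically as the silyl enol ether; allyl enters anti to OTBS, but this centre is erased in step 3.

Step 3
Reactants: 3 tert-butyldimethyl{[(1S,2S)-2-(prop-2-en-1-yl)-4-[(trimethylsilyl)oxy]cyclopent-3-en-1-yl]oxy}silane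
Product: 4 (S)-4-[(tert-butyldimethylsilyl)oxy]-3-(prop-2-en-1-yl)cyclopent-2-en-1-one
Conditions: Pd(OAc)2 (1.1 equiv), MeCN, rt
Reagents that add atoms: none
Why: Saegusa–Ito oxidation; the palladium enolate can only lose the β-hydrogen on the allyl-bearing carbon, so the enone re-forms with allyl on the β-carbon and the OTBS centre intact.

Step 4
Reactants: 5 3-methylbut-3-en-1-ol
Product: 6 3-methylbut-3-enal
Conditions: Dess–Martin periodinane, pyridine, CH2Cl2, 0 °C → rt; used at once as a solution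
Reagents that add atoms: none
Why: Dess–Martin oxidation is fast and near neutral, so the β,γ-unsaturated aldehyde is not isomerised to the conjugated enal.

Step 5
Reactants: 4 (S)-4-[(tert-butyldimethylsilyl)oxy]-3-(prop-2-en-1-yl)cyclopent-2-en-1-one; 6 3-methylbut-3-enal
Product: 8 (2S,3R,4S)-4-[(tert-butyldimethylsilyl)oxy]-2-[(1S)-1-hydroxy-3-methylbut-3-en-1-yl]-3-methyl-3-(prop-2-en-1-yl)cyclopentan-1-one, via lithium enolate 7 (not isolated)
Conditions: Me2CuLi (from MeLi, CuI), Et2O, −78 → −20 °C; ZnCl2, THF, −78 °C; then 6, −78 °C; aq NH4Cl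
Reagents that add atoms: lithium dimethylcuprate, [Li+].C[Cu-]C
Why: Three-component conjugate addition–aldol: methyl adds anti to OTBS (C1), the regiodefined enolate attacks the aldehyde on the face away from the allyl/OTBS side (C5), and the Zimmerman–Traxler chair of the cyclic E-enolate (zinc aldolate) gives the anti aldol (C6).

Step 6
Reactants: 8 (2S,3R,4S)-4-[(tert-butyldimethylsilyl)oxy]-2-[(1S)-1-hydroxy-3-methylbut-3-en-1-yl]-3-methyl-3-(prop-2-en-1-yl)cyclopentan-1-one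
Product: 9 (1R,2S,3R,4S)-4-[(tert-butyldimethylsilyl)oxy]-2-[(1S)-1-hydroxy-3-methylbut-3-en-1-yl]-3-methyl-1-(propan-2-yl)-3-(prop-2-en-1-yl)cyclopentan-1-ol
Conditions: i-PrMgCl (3 equiv), LaCl3·2LiCl (1 equiv), THF, −20 → 0 °C; aq NH4Cl
Reagents that add atoms: isopropylmagnesium chloride, CC(C)[Mg]Cl
Why: Lanthanide-promoted Grignard 1,2-addition suppresses enolisation and reduction; isopropyl enters trans to the bulky α side chain at C5, leaving the tertiary OH cis to it.

Step 7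
Reactants: 9 (1R,2S,3R,4S)-4-[(tert-butyldimethylsilyl)oxy]-2-[(1S)-1-hydroxy-3-methylbut-3-en-1-yl]-3-methyl-1-(propan-2-yl)-3-(prop-2-en-1-yl)cyclopentan-1-ol
Product: 10 (1R,2S,4R,5S,6S)-2-[(tert-butyldimethylsilyl)oxy]dauc-8-ene-4,6-diol
Conditions: second-generation Grubbs catalyst RuCl2(=CHPh)(PCy3)(H2IMes) (5 mol %), CH2Cl2 (5 mM), 40 °C
Reagents that add atoms: none
Why: Ring-closing metathesis of the allyl and methallyl groups closes the seven-membered ring as the trisubstituted C8=C9 alkene; the trans ring fusion is already fixed and no stereocentre is touched.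

Step 8
Reactants: 10 (1R,2S,4R,5S,6S)-2-[(tert-butyldimethylsilyl)oxy]dauc-8-ene-4,6-diol
Product: 11 (1R,2S,4R,5S,6S,8R,9S)-2-[(tert-butyldimethylsilyl)oxy]-8,9-epoxydaucane-4,6-diol
Conditions: VO(acac)2 (5 mol %), t-BuOOH (decane), CH2Cl2, 0 °C → rt
Reagents that add atoms: tert-butyl hydroperoxide, CC(C)(C)OO
Why: Hydroxyl-directed vanadium-catalysed epoxidation; the homoallylic C6–OH delivers the oxygen to its own face of C8=C9, giving the epoxide cis to 6-O.

Step 9
Reactants: 12 catechol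
Product: 13 2-methoxyphenol (guaiacol)
Conditions: MeI (1.0 equiv), K2CO3, acetone, 56 °C; distil
Reagents that add atoms: iodomethane, CI
Why: Williamson mono-O-methylation with one equivalent of MeI; guaiacol is separated from catechol and veratrole.

Step 10
Reactants: 13 2-methoxyphenol
Product: 14 4-bromo-2-methoxyphenol
Conditions: NBS, MeCN, 0 °C
Reagents that add atoms: N-bromosuccinimide, O=C1CCC(=O)N1Br
Why: Electrophilic aromatic bromination goes para to the more strongly activating free hydroxyl.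

Step 11
Reactants: 14 4-bromo-2-methoxyphenol
Product: 15 1-(benzyloxy)-4-bromo-2-methoxybenzene
Conditions: BnBr, K2CO3, DMF, rt
Reagents that add atoms: benzyl bromide, BrCc1ccccc1
Why: Williamson etherification protects the phenol as a benzyl ether that survives organolithium, acylation, fluoride and acetylation conditions.

Step 12
Reactants: 15 1-(benzyloxy)-4-bromo-2-methoxybenzene
Product: 17 4-(benzyloxy)-3-methoxybenzoic acid, via aryllithium 16 (not isolated)
Conditions: n-BuLi, THF, −78 °C; CO2; 1 M HCl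
Reagents that add atoms: carbon dioxide, O=C=O
Why: Bromine–lithium exchange at −78 °C followed by carboxylation of the aryllithium puts the acid para to the benzyloxy group.

Step 13
Reactants: 17 4-(benzyloxy)-3-methoxybenzoic acid
Product: 18 4-(benzyloxy)-3-methoxybenzoyl chloride
Conditions: (COCl)2, DMF (cat.), CH2Cl2, 0 °C → rt; evaporate
Reagents that add atoms: oxalyl chloride, O=C(Cl)C(=O)Cl
Why: Vilsmeier-type activation converts the acid to the acid chloride needed to acylate a hindered secondary alcohol.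

Step 14
Reactants: 11 (1R,2S,4R,5S,6S,8R,9S)-2-[(tert-butyldimethylsilyl)oxy]-8,9-epoxydaucane-4,6-diol; 18 4-(benzyloxy)-3-methoxybenzoyl chloride
Product: 19 (1R,2S,4R,5S,6S,8R,9S)-2-[(tert-butyldimethylsilyl)oxy]-8,9-epoxy-4-hydroxydaucan-6-yl 4-(benzyloxy)-3-methoxybenzoate
Conditions: DMAP (2 equiv), Et3N, CH2Cl2, 0 → 40 °C
Reagents that add atoms: none
Why: DMAP-catalysed acylation joins the two fragments at the only acylable hydroxyl (secondary C6–OH; the tertiary C4–OH is inert), and the basic medium leaves the epoxide closed.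

Step 15
Reactants: 19 (1R,2S,4R,5S,6S,8R,9S)-2-[(tert-butyldimethylsilyl)oxy]-8,9-epoxy-4-hydroxydaucan-6-yl 4-(benzyloxy)-3-methoxybenzoate
Product: 20 (1R,2S,4R,5S,6S,8R,9S)-8,9-epoxy-2,4-dihydroxydaucan-6-yl 4-(benzyloxy)-3-methoxybenzoate
Conditions: TBAF, AcOH (1:1), THF, rt → 45 °C
Reagents that add atoms: none
Why: Fluoride-mediated desilylation frees the C2–OH; acetic acid buffering protects the aryl ester and the epoxide from basic fluoride.

Step 16
Reactants: 20 (1R,2S,4R,5S,6S,8R,9S)-8,9-epoxy-2,4-dihydroxydaucan-6-yl 4-(benzyloxy)-3-methoxybenzoate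
Product: 21 (1R,2S,4R,5S,6S,8R,9S)-2-acetoxy-8,9-epoxy-4-hydroxydaucan-6-yl 4-(benzyloxy)-3-methoxybenzoate
Conditions: Ac2O, DMAP (cat.), pyridine, CH2Cl2, 0 °C → rt
Reagents that add atoms: acetic anhydride, CC(=O)OC(C)=O
Why: DMAP-catalysed acetylation takes the secondary C2–OH with retention at carbon; the tertiary C4–OH does not react and the phenol is still benzylated.

Step 17
Reactants: 21 (1R,2S,4R,5S,6S,8R,9S)-2-acetoxy-8,9-epoxy-4-hydroxydaucan-6-yl 4-(benzyloxy)-3-methoxybenzoate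
Product: 22 (1R,2S,4R,5S,6S,8R,9S)-2-acetoxy-8,9-epoxy-4-hydroxydaucan-6-yl 4-hydroxy-3-methoxybenzoate (CNP0241679.3)
Conditions: H2 (1 atm), 10% Pd/C, EtOAc, rt
Reagents that add atoms: none
Why: Hydrogenolysis cleaves only the benzyl aryl ether; the non-benzylic trisubstituted epoxide, both esters and the tertiary alcohol are stable.

## Compound list

1 | (S)-4-hydroxycyclopent-2-en-1-one | O=C1C=C[C@@H](O)C1 | starting material
2 | (S)-4-[(tert-butyldimethylsilyl)oxy]cyclopent-2-en-1-one | O=C1C=C[C@@H](O[Si](C)(C)C(C)(C)C)C1 | intermediate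
3 | tert-butyldimethyl{[(1S,2S)-2-(prop-2-en-1-yl)-4-[(trimethylsilyl)oxy]cyclopent-3-en-1-yl]oxy}silane | C[Si](C)(C)OC1=C[C@H](CC=C)[C@@H](O[Si](C)(C)C(C)(C)C)C1 | intermediate
4 | (S)-4-[(tert-butyldimethylsilyl)oxy]-3-(prop-2-en-1-yl)cyclopent-2-en-1-one | O=C1C=C(CC=C)[C@@H](O[Si](C)(C)C(C)(C)C)C1 | intermediate
5 | 3-methylbut-3-en-1-ol | CC(=C)CCO | starting material
6 | 3-methylbut-3-enal | CC(=C)CC=O | intermediate
7 | lithium (3R,4S)-4-[(tert-butyldimethylsilyl)oxy]-3-methyl-3-(prop-2-en-1-yl)cyclopent-1-en-1-olate | [Li]OC1=C[C@@](C)(CC=C)[C@@H](O[Si](C)(C)C(C)(C)C)C1 | intermediate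
8 | (2S,3R,4S)-4-[(tert-butyldimethylsilyl)oxy]-2-[(1S)-1-hydroxy-3-methylbut-3-en-1-yl]-3-methyl-3-(prop-2-en-1-yl)cyclopentan-1-one | C=C(C)C[C@H](O)[C@@H]1[C@@](C)(CC=C)[C@@H](O[Si](C)(C)C(C)(C)C)CC1=O | intermediate
9 | (1R,2S,3R,4S)-4-[(tert-butyldimethylsilyl)oxy]-2-[(1S)-1-hydroxy-3-methylbut-3-en-1-yl]-3-methyl-1-(propan-2-yl)-3-(prop-2-en-1-yl)cyclopentan-1-ol | C=C(C)C[C@H](O)[C@@H]1[C@@](C)(CC=C)[C@@H](O[Si](C)(C)C(C)(C)C)C[C@@]1(O)C(C)C | intermediate
10 | (1R,2S,4R,5S,6S)-2-[(tert-butyldimethylsilyl)oxy]dauc-8-ene-4,6-diol | O[C@H]2CC(C)=CC[C@@]3(C)[C@@H](O[Si](C)(C)C(C)(C)C)C[C@@](O)(C(C)C)[C@H]23 | intermediate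
11 | (1R,2S,4R,5S,6S,8R,9S)-2-[(tert-butyldimethylsilyl)oxy]-8,9-epoxydaucane-4,6-diol | O[C@H]2C[C@@]3(C)O[C@H]3C[C@@]3(C)[C@@H](O[Si](C)(C)C(C)(C)C)C[C@@](O)(C(C)C)[C@H]23 | intermediate
12 | catechol | Oc1ccccc1O | starting material
13 | 2-methoxyphenol | COc1ccccc1O | intermediate
14 | 4-bromo-2-methoxyphenol | COc1cc(Br)ccc1O | intermediate
15 | 1-(benzyloxy)-4-bromo-2-methoxybenzene | COc1cc(Br)ccc1OCc1ccccc1 | intermediate
16 | [4-(benzyloxy)-3-methoxyphenyl]lithium | [Li]c1ccc(OCc2ccccc2)c(OC)c1 | intermediate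
17 | 4-(benzyloxy)-3-methoxybenzoic acid | COc1cc(C(=O)O)ccc1OCc1ccccc1 | intermediate
18 | 4-(benzyloxy)-3-methoxybenzoyl chloride | COc1cc(C(=O)Cl)ccc1OCc1ccccc1 | intermediate
19 | (1R,2S,4R,5S,6S,8R,9S)-2-[(tert-butyldimethylsilyl)oxy]-8,9-epoxy-4-hydroxydaucan-6-yl 4-(benzyloxy)-3-methoxybenzoate | COc1cc(C(=O)O[C@H]2C[C@@]3(C)O[C@H]3C[C@@]3(C)[C@@H](O[Si](C)(C)C(C)(C)C)C[C@@](O)(C(C)C)[C@H]23)ccc1OCc1ccccc1 | intermediate
20 | (1R,2S,4R,5S,6S,8R,9S)-8,9-epoxy-2,4-dihydroxydaucan-6-yl 4-(benzyloxy)-3-methoxybenzoate | COc1cc(C(=O)O[C@H]2C[C@@]3(C)O[C@H]3C[C@@]3(C)[C@@H](O)C[C@@](O)(C(C)C)[C@H]23)ccc1OCc1ccccc1 | intermediate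
21 | (1R,2S,4R,5S,6S,8R,9S)-2-acetoxy-8,9-epoxy-4-hydroxydaucan-6-yl 4-(benzyloxy)-3-methoxybenzoate | COc1cc(C(=O)O[C@H]2C[C@@]3(C)O[C@H]3C[C@@]3(C)[C@@H](OC(C)=O)C[C@@](O)(C(C)C)[C@H]23)ccc1OCc1ccccc1 | intermediate
22 | (1R,2S,4R,5S,6S,8R,9S)-2-acetoxy-8,9-epoxy-4-hydroxydaucan-6-yl 4-hydroxy-3-methoxybenzoate | COc1cc(C(=O)O[C@H]2C[C@@]3(C)O[C@H]3C[C@@]3(C)[C@@H](OC(C)=O)C[C@@](O)(C(C)C)[C@H]23)ccc1O | target

## Step count

Total steps: 17.
Longest linear sequence: 11 steps (1, 2, 3, 5, 6, 7, 8, 14, 15, 16, 17). The aldehyde branch (step 4) and the aroyl branch (steps 9–13) run in parallel.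

## Steps most likely to fail, with fallbacks

**Step 5 (three-component coupling).** The enolate may deprotonate the enolisable aldehyde, or the carbinol centre C6 may come out mixed. The fallback sets out from 4 and comes back at 10.
- Me2CuLi with TMSCl converts 4 into the isolable silyl enol ether tert-butyldimethyl{[(1S,2R)-2-methyl-2-(prop-2-en-1-yl)-4-[(trimethylsilyl)oxy]cyclopent-3-en-1-yl]oxy}silane F1.
- A BF3·OEt2-promoted Mukaiyama aldol with 6 (CH2Cl2, −78 °C, no basic enolate) gives 8 together with its C6 epimer (2S,3R,4S)-4-[(tert-butyldimethylsilyl)oxy]-2-[(1R)-1-hydroxy-3-methylbut-3-en-1-yl]-3-methyl-3-(prop-2-en-1-yl)cyclopentan-1-one F2.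
- The mixture is carried through the conditions of steps 6 and 7. This gives, beside 9 and 10, the epimeric diene diol (1R,2S,3R,4S)-4-[(tert-butyldimethylsilyl)oxy]-2-[(1R)-1-hydroxy-3-methylbut-3-en-1-yl]-3-methyl-1-(propan-2-yl)-3-(prop-2-en-1-yl)cyclopentan-1-ol F3 and the bicyclic diol (1R,2S,4R,5S,6R)-2-[(tert-butyldimethylsilyl)oxy]dauc-8-ene-4,6-diol F4.
- Dess–Martin oxidation of the 10/F4 mixture converges on the single ketone (1R,2S,4R,5R)-2-[(tert-butyldimethylsilyl)oxy]-4-hydroxydauc-8-en-6-one F5.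
- Me4NBH(OAc)3 in AcOH/MeCN at −20 °C (Evans–Saksena reduction) delivers hydride from the boron bound to the C4 oxygen on the methyl face, placing the 6-OH on the opposite face, which is 10.

**Step 6 (isopropyl addition).** The hindered β-hydroxy ketone may enolise (with loss of the β-silyloxy group), be reduced, or be attacked from the wrong face. The fallback sets out from 8 and comes back at 10.
- Ring-closing metathesis of 8 with the second-generation Grubbs catalyst comes first and gives the rigid trans-fused (1R,2S,5S,6S)-2-[(tert-butyldimethylsilyl)oxy]-6-hydroxydauc-8-en-4-one F6.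
- Isopropenylmagnesium bromide with CeCl3 (THF, −78 °C) is used as the nucleophile; being sp2 it cannot act as a hydride donor and is less basic. It should add from the face opposite the angular methyl, giving (1S,3S,3aS,4S,8aR)-1-[(tert-butyldimethylsilyl)oxy]-6,8a-dimethyl-3-(prop-1-en-2-yl)-1,2,3,3a,4,5,8,8a-octahydroazulene-3,4-diol F7.
- H2 with RhCl(PPh3)3 in benzene saturates the 1,1-disubstituted isopropenyl group and spares the trisubstituted ring alkene, giving 10.

**Step 8 (directed epoxidation).** Direction by the homoallylic hydroxyl may be weak, or the Lewis-acidic vanadium may trigger transannular opening of the epoxide by the C4–OH. The fallback sets out from 10 and comes back at 19.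
- 10 is acylated first with 18 (DMAP, Et3N, CH2Cl2) to give (1R,2S,4R,5S,6S)-2-[(tert-butyldimethylsilyl)oxy]-4-hydroxydauc-8-en-6-yl 4-(benzyloxy)-3-methoxybenzoate F8.
- F8 is epoxidised without a metal, using mCPBA with NaHCO3 in CH2Cl2 at 0 °C. The angular C1 methyl screens its own face of C8=C9, so the peracid should approach from the opposite face and give 19. This face preference is a steric argument, not a directed delivery, and is less certain than the main route.

## Further compounds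

F1 | step 5 | tert-butyldimethyl{[(1S,2R)-2-methyl-2-(prop-2-en-1-yl)-4-[(trimethylsilyl)oxy]cyclopent-3-en-1-yl]oxy}silane | C[Si](C)(C)OC1=C[C@@](C)(CC=C)[C@@H](O[Si](C)(C)C(C)(C)C)C1
F2 | step 5 | (2S,3R,4S)-4-[(tert-butyldimethylsilyl)oxy]-2-[(1R)-1-hydroxy-3-methylbut-3-en-1-yl]-3-methyl-3-(prop-2-en-1-yl)cyclopentan-1-one | C=C(C)C[C@@H](O)[C@@H]1[C@@](C)(CC=C)[C@@H](O[Si](C)(C)C(C)(C)C)CC1=O
F3 | step 5 | (1R,2S,3R,4S)-4-[(tert-butyldimethylsilyl)oxy]-2-[(1R)-1-hydroxy-3-methylbut-3-en-1-yl]-3-methyl-1-(propan-2-yl)-3-(prop-2-en-1-yl)cyclopentan-1-ol | C=C(C)C[C@@H](O)[C@@H]1[C@@](C)(CC=C)[C@@H](O[Si](C)(C)C(C)(C)C)C[C@@]1(O)C(C)C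
F4 | step 5 | (1R,2S,4R,5S,6R)-2-[(tert-butyldimethylsilyl)oxy]dauc-8-ene-4,6-diol | O[C@@H]2CC(C)=CC[C@@]3(C)[C@@H](O[Si](C)(C)C(C)(C)C)C[C@@](O)(C(C)C)[C@H]23
F5 | step 5 | (1R,2S,4R,5R)-2-[(tert-butyldimethylsilyl)oxy]-4-hydroxydauc-8-en-6-one | O=C2CC(C)=CC[C@@]3(C)[C@@H](O[Si](C)(C)C(C)(C)C)C[C@@](O)(C(C)C)[C@H]23
F6 | step 6 | (1R,2S,5S,6S)-2-[(tert-butyldimethylsilyl)oxy]-6-hydroxydauc-8-en-4-one | O[C@H]2CC(C)=CC[C@@]3(C)[C@@H](O[Si](C)(C)C(C)(C)C)CC(=O)[C@H]23
F7 | step 6 | (1S,3S,3aS,4S,8aR)-1-[(tert-butyldimethylsilyl)oxy]-6,8a-dimethyl-3-(prop-1-en-2-yl)-1,2,3,3a,4,5,8,8a-octahydroazulene-3,4-diol | O[C@H]2CC(C)=CC[C@@]3(C)[C@@H](O[Si](C)(C)C(C)(C)C)C[C@@](O)(C(C)=C)[C@H]23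
F8 | step 8 | (1R,2S,4R,5S,6S)-2-[(tert-butyldimethylsilyl)oxy]-4-hydroxydauc-8-en-6-yl 4-(benzyloxy)-3-methoxybenzoate | COc1cc(C(=O)O[C@H]2CC(C)=CC[C@@]3(C)[C@@H](O[Si](C)(C)C(C)(C)C)C[C@@](O)(C(C)C)[C@H]23)ccc1OCc1ccccc1
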